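**Retrosynthetic overview**
- Feature: in ring C, O1, C2 and C3 lie in a row next to the C4 ketone and C3 bears a heteroatom. O1–C2 and C3–X can therefore both be set on one C2≡C3 triple bond conjugated with C4=O. Ring A is mirror-symmetric about the C4a···C7 axis (OMe, OMe, O7, OMe, OMe), so its two ortho methoxy oxygens are the same nucleophile.
- Endgame: target ⇐ BCl3 removal of the 7-benzyl group and the peri-chelated 5-methyl group ⇐ C3–OMe by Pd2(dba)3/tBuBrettPhos C–O coupling ⇐ 3-iodoflavone.
- Key disconnection: 3-iodoflavone ⇐ ICl-triggered 6-endo-dig closure (O1–C2 and C3–I together, loss of MeCl) of the 4-benzyloxy-2,3,5,6-tetramethoxyphenyl alkynone.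
- Alkynone ⇐ C3–C4 bond by acetylide addition to the ring A aldehyde, then oxidation. The aldehyde comes from 1,2,4,5-tetramethoxybenzene (lithiation–borylation–oxidation for O7, benzylation, bromination, Br/Li exchange–formylation). The alkyne comes from 2,4,5-trimethoxybenzaldehyde (Ohira–Bestmann).
- Ring order: rings A and B are bought as arenes; ring C is the only ring made, in the key step.

Key step: step 8

Assumption: 1,2,4,5-tetramethoxybenzene and 2,4,5-trimethoxybenzaldehyde are taken as catalogue chemicals; the target has no stereocentre, so its SMILES needs no descriptor.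

**Step 1**
Reactants: 1 1,2,4,5-tetramethoxybenzene
Product: 4 2,3,5,6-tetramethoxyphenol, via aryllithium 2 (not isolated), via lithium aryltrimethoxyborate 3 (not isolated)
Conditions: nBuLi (1.05 equiv), TMEDA, THF, 0 °C; B(OMe)3, −78 °C → rt; AcOH, 30% aq H2O2, 0 °C → rt
Reagents that add atoms: hydrogen peroxide, OO (phenol oxygen of 4); n-butyllithium, [Li]CCCC (lithium of 2 and 3); trimethyl borate, COB(OC)OC (boron and methoxy groups of 3)
Why: Directed ortho-metalation between two flanking methoxy groups gives the only aryl anion the symmetrical ring can form, and borylation–peroxide oxidation turns C–Li into C–OH at that position, which installs the future O7 as the one oxygen that differs from the four methyl ethers.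

**Step 2**
Reactants: 4 2,3,5,6-tetramethoxyphenol
Product: 5 3-(benzyloxy)-1,2,4,5-tetramethoxybenzene
Conditions: BnBr (1.2 equiv), K2CO3, DMF, 50 °C, N2
Reagents that add atoms: benzyl bromide, BrCc1ccccc1
Why: Williamson ether synthesis on the only free hydroxyl marks the future O7 with a group that survives organolithiums at −78 °C, MnO2, ICl and the basic coupling, and that leaves under the same Lewis acid as the 5-methyl group.

**Step 3**
Reactants: 5 3-(benzyloxy)-1,2,4,5-tetramethoxybenzene
Product: 6 1-(benzyloxy)-4-bromo-2,3,5,6-tetramethoxybenzene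
Conditions: NBS (1.05 equiv), dry MeCN, 0 °C → rt, dark
Reagents that add atoms: N-bromosuccinimide, O=C1CCC(=O)N1Br
Why: Electrophilic aromatic bromination can only take the single C–H of the pentaalkoxy ring, which is far more activated than the phenyl ring of the benzyl group, while dry solvent and exclusion of light suppress oxidative demethylation to a quinone and radical benzylic bromination.

**Step 4**
Reactants: 6 1-(benzyloxy)-4-bromo-2,3,5,6-tetramethoxybenzene
Product: 9 4-(benzyloxy)-2,3,5,6-tetramethoxybenzaldehyde, via aryllithium 7 (not isolated), via lithium hemiaminal alkoxide 8 (not isolated)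
Conditions: nBuLi (1.05 equiv), THF, −78 °C, 15 min; DMF (3 equiv), −78 → 0 °C; 1 M aq HCl
Reagents that add atoms: N,N-dimethylformamide, CN(C)C=O (formyl carbon and oxygen of 9); n-butyllithium, [Li]CCCC (lithium of 7 and 8)
Why: Bromine–lithium exchange at −78 °C is much faster than deprotonation of the OCH2Ph group, so 7 forms without the benzylic lithiation and Wittig rearrangement that direct lithiation of 5 would risk, and formylation with DMF (Bouveault aldehyde synthesis) rests at alkoxide 8 until the acid quench releases 9.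

**Step 5**
Reactants: 10 2,4,5-trimethoxybenzaldehyde
Product: 11 1-ethynyl-2,4,5-trimethoxybenzene
Conditions: dimethyl (1-diazo-2-oxopropyl)phosphonate (1.3 equiv), K2CO3 (2 equiv), MeOH, rt
Reagents that add atoms: dimethyl (1-diazo-2-oxopropyl)phosphonate, COP(=O)(OC)C(=[N+]=[N-])C(C)=O (terminal alkyne carbon)
Why: In the Ohira–Bestmann variant of the Seyferth–Gilbert homologation, methanolysis frees the diazomethylphosphonate anion, which adds to the non-enolisable aldehyde, expels dimethyl phosphate and loses N2 with a 1,2-hydride shift, giving the terminal alkyne under conditions mild enough for the electron-rich ring.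

**Step 6**
Reactants: 11 1-ethynyl-2,4,5-trimethoxybenzene; 9 4-(benzyloxy)-2,3,5,6-tetramethoxybenzaldehyde
Product: 14 (±)-1-[4-(benzyloxy)-2,3,5,6-tetramethoxyphenyl]-3-(2,4,5-trimethoxyphenyl)prop-2-yn-1-ol, via lithium acetylide 12 (not isolated), via lithium propargylic alkoxide 13 (not isolated)
Conditions: 11 (1.1 equiv), nBuLi (1.1 equiv), THF, −78 °C; 9, −78 → 0 °C; sat. aq NH4Cl; crude carbinol passed through Et3N-washed silica
Reagents that add atoms: n-butyllithium, [Li]CCCC (lithium of 12 and 13 only)
Why: Alkynyllithium 1,2-addition to the non-enolisable aldehyde forms the C3–C4 bond, the small linear nucleophile being little affected by the two ortho methoxy groups that would slow an acyl Sonogashira coupling of the matching aroyl chloride; the carbinol carbon forms as a racemate under no control and is flattened again in step 7.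

**Step 7**
Reactants: 14 (±)-1-[4-(benzyloxy)-2,3,5,6-tetramethoxyphenyl]-3-(2,4,5-trimethoxyphenyl)prop-2-yn-1-ol
Product: 15 1-[4-(benzyloxy)-2,3,5,6-tetramethoxyphenyl]-3-(2,4,5-trimethoxyphenyl)prop-2-yn-1-one
Conditions: activated MnO2 (15 equiv), CH2Cl2, rt
Reagents that add atoms: none
Why: MnO2 oxidises benzylic–propargylic alcohols selectively under neutral conditions, which suits a carbinol that would ionise readily in acid, and it leaves the benzyl ether, the methyl ethers and the alkyne untouched.

**Step 8**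
Reactants: 15 1-[4-(benzyloxy)-2,3,5,6-tetramethoxyphenyl]-3-(2,4,5-trimethoxyphenyl)prop-2-yn-1-one
Product: 17 7-(benzyloxy)-3-iodo-5,6,8-trimethoxy-2-(2,4,5-trimethoxyphenyl)-4H-chromen-4-one, via O-methyl oxonium chloride 16 (not isolated)
Conditions: ICl (1.05 equiv, 1 M in CH2Cl2, slow addition), CH2Cl2, −78 °C; cold aq Na2S2O3 quench
Reagents that add atoms: iodine monochloride, ClI (iodine of 17; chloride of 16)
Why: ICl delivers I+ to the C2≡C3 triple bond of 15, and because the C4 ketone withdraws from C2 while the 2,4,5-trimethoxyphenyl ring (2'- and 4'-OMe) stabilises a cation there, the iodonium ion is strongly skewed, with iodine on C3 and the positive charge on C2. One ortho methoxy oxygen of ring A attacks C2 anti to iodine, which forms O1–C2 and C3–I in one event and gives oxonium chloride 16, and chloride then takes the O-methyl group by SN2 displacement as MeCl to leave neutral 17. The closest known reaction type is the ICl-induced electrophilic cyclization of 2-methoxyaryl alkynones to 3-iodochromones and 3-iodoflavones. Ring C closes in the 6-endo-dig mode, and no stereocentre is created. The step needs attack at C2 rather than C3, that is 6-endo closure instead of 5-exo-dig closure to an aurone-type benzofuranone and instead of 5-endo-dig closure by the 2'-methoxy oxygen of ring B to a benzofuran, and both unwanted modes are disfavoured because they would place the nucleophile on C3, the alkyne carbon next to the carbonyl that carries no positive character. It also needs iodination of the alkyne rather than of an arene, which is secured by ring A having no C–H, by the alkynone deactivating ring B and by slow addition of 1.05 equiv of ICl at −78 °C; the mirror symmetry of ring A removes any choice between the two ortho oxygens, and the 7-benzyloxy oxygen cannot reach the alkyne.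

**Step 9**
Reactants: 17 7-(benzyloxy)-3-iodo-5,6,8-trimethoxy-2-(2,4,5-trimethoxyphenyl)-4H-chromen-4-one
Product: 18 7-(benzyloxy)-3,5,6,8-tetramethoxy-2-(2,4,5-trimethoxyphenyl)-4H-chromen-4-one
Conditions: Pd2(dba)3 (2.5 mol %), tBuBrettPhos (6 mol %), Cs2CO3 (1.5 equiv), MeOH (5 equiv), toluene, 70 °C
Reagents that add atoms: methanol, CO
Why: In this Buchwald–Hartwig-type C–O cross-coupling, zerovalent palladium inserts into the C3–I bond (a proven partner in Suzuki, Heck and Sonogashira couplings of 3-iodoflavones), methoxide replaces iodide on divalent palladium, and the very bulky biaryl phosphine drives C–O reductive elimination ahead of β-hydride elimination, while Cs2CO3 in toluene keeps free methoxide low (sparing C2 of the pyranone) and precipitates CsI so that iodide does not inhibit the catalyst.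

**Step 10**
Reactants: 18 7-(benzyloxy)-3,5,6,8-tetramethoxy-2-(2,4,5-trimethoxyphenyl)-4H-chromen-4-one
Product: 20 5,7-dihydroxy-3,6,8-trimethoxy-2-(2,4,5-trimethoxyphenyl)-4H-chromen-4-one (the target), via bis(dichloroboryl) ether 19 (not isolated)
Conditions: BCl3 (4 equiv), C6HMe5 (3 equiv), CH2Cl2, −78 °C (1 h) → 0 °C; 1 M aq HCl, rt
Reagents that add atoms: boron trichloride, ClB(Cl)Cl (boron and chlorine of 19 only; 20 gains nothing but hydrogen)
Why: BCl3 first ionises the 7-benzyl ether at −78 °C, with pentamethylbenzene taking up the benzyl cation by Friedel–Crafts alkylation so that rings A and B are not C-benzylated, and on warming it binds the C4 carbonyl and the peri 5-methoxy oxygen in a six-membered chelate from which chloride removes the methyl group (chelation-directed ether cleavage), while the 3-, 6-, 8- and ring B methyl ethers cannot form that chelate and stay intact until hydrolysis of 19 frees 20.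

**Compound list**
1 | 1,2,4,5-tetramethoxybenzene | COc1cc(OC)c(OC)cc1OC | starting material
2 | (2,3,5,6-tetramethoxyphenyl)lithium | [Li]c1c(OC)c(OC)cc(OC)c1OC | intermediate
3 | lithium trimethoxy(2,3,5,6-tetramethoxyphenyl)borate | [Li+].CO[B-](OC)(OC)c1c(OC)c(OC)cc(OC)c1OC | intermediate
4 | 2,3,5,6-tetramethoxyphenol | Oc1c(OC)c(OC)cc(OC)c1OC | intermediate
5 | 3-(benzyloxy)-1,2,4,5-tetramethoxybenzene | COc1cc(OC)c(OC)c(OCc2ccccc2)c1OC | intermediate
6 | 1-(benzyloxy)-4-bromo-2,3,5,6-tetramethoxybenzene | COc1c(Br)c(OC)c(OC)c(OCc2ccccc2)c1OC | intermediate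
7 | [4-(benzyloxy)-2,3,5,6-tetramethoxyphenyl]lithium | [Li]c1c(OC)c(OC)c(OCc2ccccc2)c(OC)c1OC | intermediate
8 | lithium [4-(benzyloxy)-2,3,5,6-tetramethoxyphenyl](dimethylamino)methanolate (racemic) | [Li]OC(N(C)C)c1c(OC)c(OC)c(OCc2ccccc2)c(OC)c1OC | intermediate
9 | 4-(benzyloxy)-2,3,5,6-tetramethoxybenzaldehyde | O=Cc1c(OC)c(OC)c(OCc2ccccc2)c(OC)c1OC | intermediate
10 | 2,4,5-trimethoxybenzaldehyde | COc1cc(OC)c(C=O)cc1OC | starting material
11 | 1-ethynyl-2,4,5-trimethoxybenzene | COc1cc(OC)c(C#C)cc1OC | intermediate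
12 | [(2,4,5-trimethoxyphenyl)ethynyl]lithium | [Li]C#Cc1cc(OC)c(OC)cc1OC | intermediate
13 | lithium 1-[4-(benzyloxy)-2,3,5,6-tetramethoxyphenyl]-3-(2,4,5-trimethoxyphenyl)prop-2-yn-1-olate (racemic) | [Li]OC(C#Cc1cc(OC)c(OC)cc1OC)c1c(OC)c(OC)c(OCc2ccccc2)c(OC)c1OC | intermediate
14 | 1-[4-(benzyloxy)-2,3,5,6-tetramethoxyphenyl]-3-(2,4,5-trimethoxyphenyl)prop-2-yn-1-ol (racemic) | COc1cc(OC)c(C#CC(O)c2c(OC)c(OC)c(OCc3ccccc3)c(OC)c2OC)cc1OC | intermediate
15 | 1-[4-(benzyloxy)-2,3,5,6-tetramethoxyphenyl]-3-(2,4,5-trimethoxyphenyl)prop-2-yn-1-one | COc1cc(OC)c(C#CC(=O)c2c(OC)c(OC)c(OCc3ccccc3)c(OC)c2OC)cc1OC | intermediate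
16 | 7-(benzyloxy)-3-iodo-5,6,8-trimethoxy-1-methyl-4-oxo-2-(2,4,5-trimethoxyphenyl)-4H-chromen-1-ium chloride | COc1cc(OC)c(C2=C(I)C(=O)c3c(OC)c(OC)c(OCc4ccccc4)c(OC)c3[O+]2C)cc1OC.[Cl-] | intermediate
17 | 7-(benzyloxy)-3-iodo-5,6,8-trimethoxy-2-(2,4,5-trimethoxyphenyl)-4H-chromen-4-one | COc1cc(OC)c(-c2oc3c(OC)c(OCc4ccccc4)c(OC)c(OC)c3c(=O)c2I)cc1OC | intermediate
18 | 7-(benzyloxy)-3,5,6,8-tetramethoxy-2-(2,4,5-trimethoxyphenyl)-4H-chromen-4-one | COc1cc(OC)c(-c2oc3c(OC)c(OCc4ccccc4)c(OC)c(OC)c3c(=O)c2OC)cc1OC | intermediate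
19 | 5,7-bis[(dichloroboranyl)oxy]-3,6,8-trimethoxy-2-(2,4,5-trimethoxyphenyl)-4H-chromen-4-one (5-O-boron chelated to the C4 carbonyl) | COc1cc(OC)c(-c2oc3c(OC)c(OB(Cl)Cl)c(OC)c(OB(Cl)Cl)c3c(=O)c2OC)cc1OC | intermediate
20 | 5,7-dihydroxy-3,6,8,2',4',5'-hexamethoxyflavone | COc1cc(OC)c(-c2oc3c(OC)c(O)c(OC)c(O)c3c(=O)c2OC)cc1OC | target

**Totals**
Total step count: 10. Longest linear sequence: 9 (steps 1–4 and 6–10, from 1).

**Steps most likely to fail**

Step 8 (key step). The possible failures are:
- iodination of ring B in competition with the alkyne;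
- plain addition of ICl across the triple bond without ring closure, because the di-ortho-substituted aryl ketone must turn into the plane of the alkynone before oxygen can reach C2;
- closure by the 2'-methoxy oxygen.

The fallback sets out from 9 and returns at 17. It frees the nucleophile before the alkyne is present and brings in iodine only after ring C exists, so no electrophile has to choose between alkyne and arenes.
- MgI2·OEt2 in Et2O/toluene (chelation-directed mono-demethylation of a 2,6-dimethoxybenzaldehyde) should give 4-(benzyloxy)-2-hydroxy-3,5,6-trimethoxybenzaldehyde F1.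
- Two equivalents of acetylide 12 should add to give 1-[4-(benzyloxy)-2-hydroxy-3,5,6-trimethoxyphenyl]-3-(2,4,5-trimethoxyphenyl)prop-2-yn-1-ol F2.
- MnO2 should oxidise this to 1-[4-(benzyloxy)-2-hydroxy-3,5,6-trimethoxyphenyl]-3-(2,4,5-trimethoxyphenyl)prop-2-yn-1-one F3.
- Catalytic DMAP in DMF should close ring C by 6-endo oxa-Michael addition to 7-(benzyloxy)-5,6,8-trimethoxy-2-(2,4,5-trimethoxyphenyl)-4H-chromen-4-one F4.
- LiN(iPr)2 in THF at −78 °C should deprotonate C3, the known lithiation site of flavones, to [7-(benzyloxy)-5,6,8-trimethoxy-4-oxo-2-(2,4,5-trimethoxyphenyl)-4H-chromen-3-yl]lithium F5, which I2 converts into 17.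

Step 9. The possible failures are:
- hydrodeiodination through β-hydride elimination from the palladium methoxide;
- slow oxidative addition at a C3 flanked by the carbonyl and the ortho-substituted ring B;
- attack of methoxide at C2, with opening and contraction of the pyranone.

The fallback sets out from 17 and returns at 18. It reverses the polarity at C3, which becomes the nucleophile while oxygen becomes the electrophile.
- iPrMgCl·LiCl in THF at −40 °C (iodine–magnesium exchange on an α-iodo-β-alkoxy enone) should give [7-(benzyloxy)-5,6,8-trimethoxy-4-oxo-2-(2,4,5-trimethoxyphenyl)-4H-chromen-3-yl]magnesium chloride F6.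
- B(OMe)3 should give dimethyl [7-(benzyloxy)-5,6,8-trimethoxy-4-oxo-2-(2,4,5-trimethoxyphenyl)-4H-chromen-3-yl]boronate F7.
- AcOH/H2O2, the established way from 3-metalated flavones to flavonols, should give 7-(benzyloxy)-3-hydroxy-5,6,8-trimethoxy-2-(2,4,5-trimethoxyphenyl)-4H-chromen-4-one F8.
- MeI and K2CO3 in acetone methylate the only free hydroxyl to give 18.

Step 10. The possible failures are:
- further demethylation at O6, O8 or O3 once boron is bound to the neighbouring 5-, 7- and carbonyl oxygens;
- C-benzylation of an electron-rich ring if the scavenger is outrun;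
- incomplete cleavage of the 5-methyl ether at a temperature low enough to avoid the first two.

The fallback sets out from 18 and returns at 20. It removes the two groups by unrelated mechanisms, so each can be tuned alone.
- H2 over Pd/C in EtOAc (hydrogenolysis, no Lewis acid and no benzyl cation) should give 7-hydroxy-3,5,6,8-tetramethoxy-2-(2,4,5-trimethoxyphenyl)-4H-chromen-4-one F9.
- Anhydrous AlCl3 in MeCN, followed by dilute aq HCl, should then cleave only the peri-chelated 5-methyl ether to give 20. The nitrile solvent tempers this Lewis acid, which is well used for 5-demethylation of polymethoxyflavones.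

**Further compounds**
F1 | step 8 | 4-(benzyloxy)-2-hydroxy-3,5,6-trimethoxybenzaldehyde | O=Cc1c(O)c(OC)c(OCc2ccccc2)c(OC)c1OC
F2 | step 8 | 1-[4-(benzyloxy)-2-hydroxy-3,5,6-trimethoxyphenyl]-3-(2,4,5-trimethoxyphenyl)prop-2-yn-1-ol (racemic) | COc1cc(OC)c(C#CC(O)c2c(O)c(OC)c(OCc3ccccc3)c(OC)c2OC)cc1OC
F3 | step 8 | 1-[4-(benzyloxy)-2-hydroxy-3,5,6-trimethoxyphenyl]-3-(2,4,5-trimethoxyphenyl)prop-2-yn-1-one | COc1cc(OC)c(C#CC(=O)c2c(O)c(OC)c(OCc3ccccc3)c(OC)c2OC)cc1OC
F4 | step 8 | 7-(benzyloxy)-5,6,8-trimethoxy-2-(2,4,5-trimethoxyphenyl)-4H-chromen-4-one | COc1cc(OC)c(-c2cc(=O)c3c(OC)c(OC)c(OCc4ccccc4)c(OC)c3o2)cc1OC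
F5 | step 8 | [7-(benzyloxy)-5,6,8-trimethoxy-4-oxo-2-(2,4,5-trimethoxyphenyl)-4H-chromen-3-yl]lithium | COc1cc(OC)c(-c2oc3c(OC)c(OCc4ccccc4)c(OC)c(OC)c3c(=O)c2[Li])cc1OC
F6 | step 9 | [7-(benzyloxy)-5,6,8-trimethoxy-4-oxo-2-(2,4,5-trimethoxyphenyl)-4H-chromen-3-yl]magnesium chloride | COc1cc(OC)c(-c2oc3c(OC)c(OCc4ccccc4)c(OC)c(OC)c3c(=O)c2[Mg]Cl)cc1OC
F7 | step 9 | dimethyl [7-(benzyloxy)-5,6,8-trimethoxy-4-oxo-2-(2,4,5-trimethoxyphenyl)-4H-chromen-3-yl]boronate | COc1cc(OC)c(-c2oc3c(OC)c(OCc4ccccc4)c(OC)c(OC)c3c(=O)c2B(OC)OC)cc1OC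
F8 | step 9 | 7-(benzyloxy)-3-hydroxy-5,6,8-trimethoxy-2-(2,4,5-trimethoxyphenyl)-4H-chromen-4-one | COc1cc(OC)c(-c2oc3c(OC)c(OCc4ccccc4)c(OC)c(OC)c3c(=O)c2O)cc1OC
F9 | step 10 | 7-hydroxy-3,5,6,8-tetramethoxy-2-(2,4,5-trimethoxyphenyl)-4H-chromen-4-one | COc1cc(OC)c(-c2oc3c(OC)c(O)c(OC)c(OC)c3c(=O)c2OC)cc1OC
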